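**Retrosynthetic overview**

1. Feature: ring B (C1' CO2H, C2' OH, C3' H, C4' O-aryl, C5' OMe, C6' heptyl) carries para oxygens at C2' and C5'. The unit C2'–C3'–C4'–C5' with its three oxygens is a 4-aryloxy-2-silyloxyfuran, and C1'–C6' is the triple bond of a dec-2-ynoate.
2. Key disconnection: ring B is cut at C1'–C2' and C5'–C6' into furan 7 and ynoate 10. The furan ring oxygen ends as the free C5' phenol and the silyl ether stays on C2'.
3. The diaryl ether bond O–C4' goes back to ring A phenol 4 and 4-bromofuran-2(5H)-one by addition–elimination. Phenol 4 comes from 5-heptylresorcinol by carboxylation, benzyl ester formation and 4-O-methylation.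
4. Endgame: O-methylation at C5', desilylation at C2', hydrogenolysis of both benzyl esters.
5. Ring order: ring A is bought as the arene, the butenolide is aromatized to the furan by silylation, and ring B is formed last on the furan carbons.

Key step: step 7

Remark: the target has no stereocenter. Adduct 11 is racemic and is not isolated. 5-Heptylresorcinol, 4-bromofuran-2(5H)-one and non-1-yne are taken as purchasable.

**Route**

Step 1
Reactants: 1 5-heptylresorcinol
Product: 2 2-heptyl-4,6-dihydroxybenzoic acid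
Conditions: MeOMgOCO2Me (2 M in DMF, 3 equiv), 120 °C, N2 sweep; then cold 2 M HCl
Reagents that add atoms: magnesium methyl carbonate, COC(=O)O[Mg]OC
Why: Chelation-assisted Kolbe–Schmitt-type carboxylation with Stiles' reagent should place the carboxyl on the ring carbon ortho to one hydroxyl and para to the other, the magnesium salicylate chelate holding the acid until the cold quench.

Step 2
Reactants: 2 2-heptyl-4,6-dihydroxybenzoic acid
Product: 3 benzyl 2-heptyl-4,6-dihydroxybenzoate
Conditions: BnBr (1.05 equiv), KHCO3, DMF, rt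
Reagents that add atoms: benzyl bromide, BrCc1ccccc1
Why: Carboxylate SN2 alkylation; hydrogencarbonate ionizes only the carboxylic acid, so both phenols should stay free.

Step 3
Reactants: 3 benzyl 2-heptyl-4,6-dihydroxybenzoate
Product: 4 benzyl 2-heptyl-6-hydroxy-4-methoxybenzoate
Conditions: MeI (1.1 equiv), K2CO3 (1.1 equiv), acetone, rt
Reagents that add atoms: iodomethane, CI
Why: Williamson ether synthesis that should be selective for the more acidic para hydroxyl, because the ortho hydroxyl is held in a hydrogen bond to the ester carbonyl.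

Step 4
Reactants: 4 benzyl 2-heptyl-6-hydroxy-4-methoxybenzoate; 5 4-bromofuran-2(5H)-one
Product: 6 benzyl 2-heptyl-4-methoxy-6-[(5-oxo-2,5-dihydrofuran-3-yl)oxy]benzoate
Conditions: K2CO3, DMF, rt
Reagents that add atoms: none
Why: Addition–elimination (vinylogous acyl substitution) of the phenoxide at the beta carbon of the bromobutenolide should give the aryl tetronate, with the ether oxygen bound to sp2 carbon.

Step 5
Reactants: 6 benzyl 2-heptyl-4-methoxy-6-[(5-oxo-2,5-dihydrofuran-3-yl)oxy]benzoate
Product: 7 benzyl 2-heptyl-4-methoxy-6-{[5-(triisopropylsilyloxy)furan-3-yl]oxy}benzoate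
Conditions: TIPSOTf (1.2 equiv), Et3N (1.5 equiv), CH2Cl2, 0 °C; pentane trituration, filtration, used at once
Reagents that add atoms: triisopropylsilyl trifluoromethanesulfonate, CC(C)[Si](OS(=O)(=O)C(F)(F)F)(C(C)C)C(C)C
Why: Soft enolization, that is O-silylation of the lactone carbonyl and removal of a C5 proton by the amine, should give the aromatic 2-silyloxyfuran as it does with alkyl tetronates; the benzoate ester cannot enolize.

Step 6
Reactants: 8 non-1-yne
Product: 10 benzyl dec-2-ynoate, via lithium non-1-ynide 9 (not isolated)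
Conditions: n-BuLi, THF, −78 °C; then added to BnOCOCl, −78 °C to rt
Reagents that add atoms: benzyl chloroformate, O=C(Cl)OCc1ccccc1
Why: Deprotonation of the terminal alkyne and C-acylation of the lithium acetylide with a chloroformate, a standard route to alk-2-ynoates.

Step 7
Reactants: 7 benzyl 2-heptyl-4-methoxy-6-{[5-(triisopropylsilyloxy)furan-3-yl]oxy}benzoate; 10 benzyl dec-2-ynoate
Product: 12 benzyl 4-{2-[(benzyloxy)carbonyl]-3-heptyl-5-methoxyphenoxy}-6-heptyl-5-hydroxy-2-(triisopropylsilyloxy)benzoate, via 7-oxanorbornadiene cycloadduct 11 (not isolated)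
Conditions: 10 (3 equiv), 2,6-di-tert-butylpyridine (0.1 equiv), PhMe, 120 °C, sealed tube
Reagents that add atoms: none
Why: The electron-rich silyloxyfuran should act as the diene in a normal-demand Diels–Alder reaction with the ynoate (concerted and asynchronous, or a vinylogous Mukaiyama–Michael addition followed by closure of the allenoate onto the silyloxocarbenium ion, both giving 11), which forms C5'–C6' from furan C5 and the heptyl-bearing alkyne carbon and C1'–C2' from furan C2 and the ester-bearing alkyne carbon. The closest known reaction type is the cycloaddition of 2-silyloxyfurans with acetylenic esters, whose 1-silyloxy-7-oxanorbornadienes open to hydroquinone monosilyl ethers. Ring B is closed by this intermolecular (4+2) cycloaddition; the oxygen bridge of 11 then ionizes at the bridgehead bearing the silyloxy group, and loss of the C5' proton aromatizes the ring and leaves the former bridge oxygen as the free C5' phenol. No stereocenter is kept, since the two bridgehead centres of racemic 11 vanish on aromatization. The step needs regioselectivity, and this is secured because furan C5 is both the gamma carbon of the silyl dienolate and the beta carbon of the aryl enol ether, so it carries the largest HOMO coefficient and bonds to the beta carbon of the ynoate. It also needs bridge opening in one direction only, which the silyloxy group secures, so the two para oxygens leave the step differentiated as silyl ether at C2' and phenol at C5'.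

Step 8
Reactants: 12 benzyl 4-{2-[(benzyloxy)carbonyl]-3-heptyl-5-methoxyphenoxy}-6-heptyl-5-hydroxy-2-(triisopropylsilyloxy)benzoate
Product: 13 benzyl 4-{2-[(benzyloxy)carbonyl]-3-heptyl-5-methoxyphenoxy}-6-heptyl-5-methoxy-2-(triisopropylsilyloxy)benzoate
Conditions: MeI (1.5 equiv), K2CO3, acetone, 45 °C
Reagents that add atoms: iodomethane, CI
Why: Williamson methylation of the only free phenol; the aryl triisopropylsilyl ether should survive anhydrous carbonate, and if it were lost the hydrogen-bonded C2' hydroxyl would still methylate far more slowly.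

Step 9
Reactants: 13 benzyl 4-{2-[(benzyloxy)carbonyl]-3-heptyl-5-methoxyphenoxy}-6-heptyl-5-methoxy-2-(triisopropylsilyloxy)benzoate
Product: 14 benzyl 4-{2-[(benzyloxy)carbonyl]-3-heptyl-5-methoxyphenoxy}-6-heptyl-2-hydroxy-5-methoxybenzoate
Conditions: Bu4NF (1.1 equiv), AcOH (1.1 equiv), THF, 0 °C
Reagents that add atoms: none
Why: Fluoride-induced cleavage of the aryl silyl ether; the acetic acid buffer keeps the benzyl esters and the diaryl ether untouched.

Step 10
Reactants: 14 benzyl 4-{2-[(benzyloxy)carbonyl]-3-heptyl-5-methoxyphenoxy}-6-heptyl-2-hydroxy-5-methoxybenzoate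
Product: 15 4-(2-carboxy-3-heptyl-5-methoxyphenoxy)-6-heptyl-2-hydroxy-5-methoxybenzoic acid
Conditions: H2 (1 atm), Pd/C (10 wt %), EtOAc, rt
Reagents that add atoms: none
Why: Catalytic hydrogenolysis of both benzyl esters at room temperature should free the two acids without heat, so the salicylic acid of ring B is not exposed to decarboxylating conditions; aryl ethers are inert.

**Compound list**

1 | 5-heptylresorcinol | CCCCCCCc1cc(O)cc(O)c1 | starting material
2 | 2-heptyl-4,6-dihydroxybenzoic acid | CCCCCCCc1cc(O)cc(O)c1C(=O)O | intermediate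
3 | benzyl 2-heptyl-4,6-dihydroxybenzoate | CCCCCCCc1cc(O)cc(O)c1C(=O)OCc1ccccc1 | intermediate
4 | benzyl 2-heptyl-6-hydroxy-4-methoxybenzoate | CCCCCCCc1cc(OC)cc(O)c1C(=O)OCc1ccccc1 | intermediate
5 | 4-bromofuran-2(5H)-one | O=C1C=C(Br)CO1 | starting material
6 | benzyl 2-heptyl-4-methoxy-6-[(5-oxo-2,5-dihydrofuran-3-yl)oxy]benzoate | CCCCCCCc1cc(OC)cc(OC2=CC(=O)OC2)c1C(=O)OCc1ccccc1 | intermediate
7 | benzyl 2-heptyl-4-methoxy-6-{[5-(triisopropylsilyloxy)furan-3-yl]oxy}benzoate | CCCCCCCc1cc(OC)cc(Oc2coc(O[Si](C(C)C)(C(C)C)C(C)C)c2)c1C(=O)OCc1ccccc1 | intermediate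
8 | non-1-yne | C#CCCCCCCC | starting material
9 | lithium non-1-ynide (not isolated) | [Li]C#CCCCCCCC | intermediate
10 | benzyl dec-2-ynoate | CCCCCCCC#CC(=O)OCc1ccccc1 | intermediate
11 | benzyl 5-{2-[(benzyloxy)carbonyl]-3-heptyl-5-methoxyphenoxy}-3-heptyl-1-(triisopropylsilyloxy)-7-oxabicyclo[2.2.1]hepta-2,5-diene-2-carboxylate (racemic, not isolated) | CCCCCCCC1=C(C(=O)OCc2ccccc2)C2(O[Si](C(C)C)(C(C)C)C(C)C)C=C(Oc3cc(OC)cc(CCCCCCC)c3C(=O)OCc3ccccc3)C1O2 | intermediate
12 | benzyl 4-{2-[(benzyloxy)carbonyl]-3-heptyl-5-methoxyphenoxy}-6-heptyl-5-hydroxy-2-(triisopropylsilyloxy)benzoate | CCCCCCCc1cc(OC)cc(Oc2cc(O[Si](C(C)C)(C(C)C)C(C)C)c(C(=O)OCc3ccccc3)c(CCCCCCC)c2O)c1C(=O)OCc1ccccc1 | intermediate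
13 | benzyl 4-{2-[(benzyloxy)carbonyl]-3-heptyl-5-methoxyphenoxy}-6-heptyl-5-methoxy-2-(triisopropylsilyloxy)benzoate | CCCCCCCc1cc(OC)cc(Oc2cc(O[Si](C(C)C)(C(C)C)C(C)C)c(C(=O)OCc3ccccc3)c(CCCCCCC)c2OC)c1C(=O)OCc1ccccc1 | intermediate
14 | benzyl 4-{2-[(benzyloxy)carbonyl]-3-heptyl-5-methoxyphenoxy}-6-heptyl-2-hydroxy-5-methoxybenzoate | CCCCCCCc1cc(OC)cc(Oc2cc(O)c(C(=O)OCc3ccccc3)c(CCCCCCC)c2OC)c1C(=O)OCc1ccccc1 | intermediate
15 | 4-(2-carboxy-3-heptyl-5-methoxyphenoxy)-6-heptyl-2-hydroxy-5-methoxybenzoic acid | CCCCCCCc1cc(OC)cc(Oc2cc(O)c(C(=O)O)c(CCCCCCC)c2OC)c1C(=O)O | target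

**Step count and risk**

Total step count: 10. Longest linear sequence: 9 steps (steps 1–5 and 7–10); step 6 is a one-step branch.

Steps most likely to fail:

Step 7. The beta-heptyl ynoate is a weak dienophile, so cycloaddition may be slower than thermal desilylation of the furan or than open-chain Michael addition that does not close. The fallback sets out from furan 7 and acetylide 9 and changes the two-carbon partner to an ynal. Acetylide 9, generated as in step 6, would be formylated with DMF (THF, −78 °C, cold dilute HCl quench) to dec-2-ynal F1. This much more electrophilic dienophile should add to 7 in PhMe at rt to 60 °C with the same regiochemistry, and bridge opening would give benzyl 2-[4-formyl-3-heptyl-2-hydroxy-5-(triisopropylsilyloxy)phenoxy]-6-heptyl-4-methoxybenzoate F2. Methylation (MeI, K2CO3, acetone) would give benzyl 2-[4-formyl-3-heptyl-2-methoxy-5-(triisopropylsilyloxy)phenoxy]-6-heptyl-4-methoxybenzoate F3. Pinnick oxidation (NaClO2, NaH2PO4, 2-methylbut-2-ene, t-BuOH/H2O) would give 4-{2-[(benzyloxy)carbonyl]-3-heptyl-5-methoxyphenoxy}-6-heptyl-5-methoxy-2-(triisopropylsilyloxy)benzoic acid F4. Benzylation (BnBr, KHCO3, DMF) brings the fallback back to the route at 13.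

Step 4. The hydrogen-bonded, ortho-disubstituted phenoxide may substitute slowly, while base-induced self-condensation of the bromobutenolide through its C5 anion consumes the electrophile. The fallback sets out from phenol 4 and builds the butenolide on the phenol oxygen. Conjugate addition of 4 to purchased ethyl 4-hydroxybut-2-ynoate (DABCO 0.2 equiv, MeCN, rt then 60 °C) should give, after equilibration of the enol ether geometry, ethyl (2E)-3-{2-[(benzyloxy)carbonyl]-3-heptyl-5-methoxyphenoxy}-4-hydroxybut-2-enoate F5. Its hydroxymethyl group is cis to the ester and should lactonize with loss of ethanol, coming back to the route at 6.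

Step 1. Carboxylation may go to the ring carbon between the two hydroxyls, or the acid may decarboxylate back to 1 at the temperature needed. The fallback sets out from 1 and brings in the carboxyl carbon as an aldehyde. Vilsmeier–Haack formylation (POCl3, DMF, 0 °C to rt, ice-water hydrolysis) should give 2-heptyl-4,6-dihydroxybenzaldehyde F6. Selective para methylation (MeI, K2CO3, acetone) would give 2-heptyl-6-hydroxy-4-methoxybenzaldehyde F7. Pinnick oxidation (NaClO2, NaH2PO4, 2-methylbut-2-ene, t-BuOH/H2O) would give 2-heptyl-6-hydroxy-4-methoxybenzoic acid F8. Benzylation (BnBr, KHCO3, DMF) comes back to the route at 4.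

**Further compounds**

F1 | step 7 | dec-2-ynal | CCCCCCCC#CC=O
F2 | step 7 | benzyl 2-[4-formyl-3-heptyl-2-hydroxy-5-(triisopropylsilyloxy)phenoxy]-6-heptyl-4-methoxybenzoate | CCCCCCCc1cc(OC)cc(Oc2cc(O[Si](C(C)C)(C(C)C)C(C)C)c(C=O)c(CCCCCCC)c2O)c1C(=O)OCc1ccccc1
F3 | step 7 | benzyl 2-[4-formyl-3-heptyl-2-methoxy-5-(triisopropylsilyloxy)phenoxy]-6-heptyl-4-methoxybenzoate | CCCCCCCc1cc(OC)cc(Oc2cc(O[Si](C(C)C)(C(C)C)C(C)C)c(C=O)c(CCCCCCC)c2OC)c1C(=O)OCc1ccccc1
F4 | step 7 | 4-{2-[(benzyloxy)carbonyl]-3-heptyl-5-methoxyphenoxy}-6-heptyl-5-methoxy-2-(triisopropylsilyloxy)benzoic acid | CCCCCCCc1cc(OC)cc(Oc2cc(O[Si](C(C)C)(C(C)C)C(C)C)c(C(=O)O)c(CCCCCCC)c2OC)c1C(=O)OCc1ccccc1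
F5 | step 4 | ethyl (2E)-3-{2-[(benzyloxy)carbonyl]-3-heptyl-5-methoxyphenoxy}-4-hydroxybut-2-enoate | CCOC(=O)/C=C(\CO)Oc1cc(OC)cc(CCCCCCC)c1C(=O)OCc1ccccc1
F6 | step 1 | 2-heptyl-4,6-dihydroxybenzaldehyde | CCCCCCCc1cc(O)cc(O)c1C=O
F7 | step 1 | 2-heptyl-6-hydroxy-4-methoxybenzaldehyde | CCCCCCCc1cc(OC)cc(O)c1C=O
F8 | step 1 | 2-heptyl-6-hydroxy-4-methoxybenzoic acid | CCCCCCCc1cc(OC)cc(O)c1C(=O)O
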